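In a one-step world electrophile meets nucleophile one-for-one and the flask is over, so I reckon with what is left and not with what is made.

| flask | electrophile | free base | protonated nucleophile | temperature | remark | time |
|---|---|---|---|---|---|---|
| green | 0.013 M | 2 equiv | 1.2 equiv | 10 °C | run made earlier |  |
| grey | 0.030 M | 2 equiv | 1.2 equiv | 30 °C | run made earlier |  |
| dawn | 0.020 M | 2.00 equiv | 1.20 equiv | 25 °C |  | 1.5 h |
| winter | 0.020 M | 2.00 equiv | 1.20 equiv | 35 °C |  | 1.5 h |

green run (percent of the electrophile charged)

| time / h | electrophile / % | target / % | isomer of the product / % |
|---|---|---|---|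
| 0.250 | 95 | 4 | 0 |
| 0.500 | 89 | 8 | 0 |
| 1.33 | 83 | 12 | 2 |
| 3.00 | 67 | 19 | 11 |

grey run (percent of the electrophile charged)

| time / min | electrophile / % | target / % | isomer of the product / % |
|---|---|---|---|
| 25.0 | 60 | 32 | 11 |
| 50.0 | 46 | 39 | 19 |
| 60.0 | 39 | 39 | 23 |
| 90.0 | 33 | 45 | 24 |

(standard deviation of a reading: 2 percentage points)

1. which of these there is most of at the end, counted by the electrophile in it, dawn (electrophile / isomer of the product / target)
2. which of these there is most of at the end, counted by the electrophile in it, winter (electrophile / isomer of the product / target)
3. how much there is at the end of the one of these that leads, in percent of the electrophile charged: dawn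
4. how much there is at the end of the one of these that leads, in percent of the electrophile charged: winter



I climb the ladder from the fastest rung. First, I assume the free base hands out nucleophile from its protonated form at once. Next comes the isomer: the grey run's isomer-to-target ratio reads 0.487 at 50.0 min and 0.533 at 90.0 min, so I treat that pair as balanced and split whatever electrophile has reacted in that ratio.

The slowest rung is the pairing. Counting one protonated nucleophile for each electrophile, I take the logarithm of nucleophile share left over electrophile share left to grow as constant times surplus nucleophile concentration times time. The last readings give 32.4 L mol⁻¹ h⁻¹ in the grey run and 10.1 L mol⁻¹ h⁻¹ in the green run. Taking an equal factor for each degree, I get for dawn the pairing constant 24.2 L mol⁻¹ h⁻¹.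

With dawn's charge its pairing clock, one over constant times concentration, is 2.07 h, longer than the 1.5 h allowed. So I expect 51.6% of the electrophile left in dawn, and it leads. Winter's constant, 43.3 L mol⁻¹ h⁻¹, leaves 36.0%, and the split gives 41.8% of target, which leads.

The forecast names electrophile at 49% for dawn and target at 39% for winter, “so target narrowly leads electrophile”, both lower than my figures .

The flasks give electrophile at 48.5% in dawn and target at 43.7% in winter.

    acid set free + free base ⇌ salt of the base, settled at all times (K = 53000 L mol⁻¹, ΔH = 8.00 kJ mol⁻¹)
    target ⇌ isomer of the product (K = 0.600, k = 9.60 × 10⁻⁴ s⁻¹, Ea = 83.0 kJ mol⁻¹, ΔH = −9.00 kJ mol⁻¹)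
    electrophile + nucleophile ⇌ acid set free + target (K = 0.350, k = 0.0380 L mol⁻¹ s⁻¹, Ea = 44.0 kJ mol⁻¹, ΔH = −38.0 kJ mol⁻¹)
    nucleophile + acid set free ⇌ protonated nucleophile, settled at all times (K = 2.80 × 10⁵ L mol⁻¹, ΔH = −39.0 kJ mol⁻¹)
    (constants at 25 °C)

In dawn, target and isomer relax together with a half-life of 0.0752 h by that step alone, far shorter than the pairing clock of 2.07 h. At the end of dawn, isomer stands to target at 0.575, while electrophile keeps its lead. With all else as stated, electrophile and target stand level at 30.7 °C.

Now take dawn's flask at 10 °C. The same factor brings the pairing constant down to 10.1 L mol⁻¹ h⁻¹, which leaves 72.7% of the electrophile. That flask computes to 74%.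

The earlier runs and the new flask are calculated from invented constants; noise was put on by code.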